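**Retrosynthetic overview**
1. Target ⇒ macrocyclic C8 alcohol + O-silylated (E)-4-hydroxy-2-methylbut-2-enoic acid (Yamaguchi esterification, then desilylation).
2. Ten-membered carbocycle (formed last) ⇒ ring-closing metathesis closing C1=C10 (Z) of a cis-lactone that carries a butenyl-epoxide arm and a methallyl arm.
3. cis-α-Methylene-γ-butyrolactone (formed second; C6–C7 bond, C6 and C7 stereocentres) ⇒ chromium-catalysed, ligand-controlled 2-(methoxycarbonyl)allylation joining a west epoxy aldehyde and an east allylic bromide.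
4. West (epoxide ring formed first): Sharpless epoxidation of a (Z)-dienol from Pd-catalysed Kumada coupling of (Z)-3-iodobut-2-en-1-ol. East: glyoxylate–ene reaction (sets C8), vinylalumination, SN2′ bromination.
5. Side chain: cross-metathesis of methyl methacrylate with allyl silyl ether, then saponification.

Assumption: the SMILES is taken literally (cis-fused 6,12-lactone, cis-4,5-epoxide, 1(10)Z, 2′E; 4R,5S,6S,7S,8R; germacrane locants C1–C15 are used throughout), and the ligand enantiomer in step 13 is the one that sends the allyl group to the Si face of the aldehyde.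

**Route**

Step 1
Reactants: 1 but-2-yn-1-ol
Product: 3 (2Z)-3-iodobut-2-en-1-ol, via cyclic sodium alkenylalanate 2 (not isolated)
Conditions: NaAlH2(OCH2CH2OMe)2 (1.5 equiv), THF, 0 °C to rt; then I2, THF, −78 °C to 0 °C; aq. Na2S2O3 / potassium sodium tartrate
Reagents that add atoms: iodine (II)
Why: Hydroxyl-directed trans-hydroalumination places aluminium on C3 in a five-membered alkoxyalanate, and iodinolysis with retention gives the vinyl iodide with I cis to CH2OH, which fixes the later cis relationship of C3 and C6 at the epoxide.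

Step 2
Reactants: 3 (2Z)-3-iodobut-2-en-1-ol; 4 but-3-enylmagnesium bromide
Product: 5 (2Z)-3-methylhepta-2,6-dien-1-ol
Conditions: 4 (2.5 equiv), Pd(dppf)Cl2 (3 mol %), THF, 0 °C to rt; aq. NH4Cl
Reagents that add atoms: none
Why: Pd-catalysed Kumada–Corriu sp2–sp3 coupling proceeds with retention of olefin geometry, the first equivalent of Grignard only forming the magnesium alkoxide and the dppf ligand suppressing β-hydride elimination.

Step 3
Reactants: 5 (2Z)-3-methylhepta-2,6-dien-1-ol
Product: 6 [(2S,3R)-3-(but-3-en-1-yl)-3-methyloxiran-2-yl]methanol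
Conditions: Ti(OiPr)4 (10 mol %), L-(+)-diethyl tartrate (14 mol %), t-BuOOH (2 equiv, decane), 4 Å MS, CH2Cl2, −25 °C
Reagents that add atoms: tert-butyl hydroperoxide (CC(C)(C)OO)
Why: Sharpless asymmetric epoxidation touches only the allylic-alcohol olefin, and L-(+)-tartrate delivers oxygen to the face that gives the (2S,3R) cis-epoxide (C5 S, C4 R), as it does with nerol.

Step 4
Reactants: 6 [(2S,3R)-3-(but-3-en-1-yl)-3-methyloxiran-2-yl]methanol
Product: 7 (2R,3R)-3-(but-3-en-1-yl)-3-methyloxirane-2-carbaldehyde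
Conditions: TEMPO (10 mol %), PhI(OAc)2 (1.1 equiv), CH2Cl2, rt; used at once
Reagents that add atoms: none
Why: Oxoammonium (TEMPO) oxidation of the primary alcohol stops at the aldehyde under near-neutral conditions that leave the epoxide and its stereocentres untouched (the descriptor at C5 changes only by priority).

Step 5
Reactants: 8 ethyl glyoxylate; 9 2-methylpropene
Product: 10 ethyl (2R)-2-hydroxy-4-methylpent-4-enoate
Conditions: (R)-BINOL (10 mol %), Ti(OiPr)2Cl2 (10 mol %), 4 Å MS, CH2Cl2, −30 °C, 9 in excess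
Reagents that add atoms: none
Why: Mikami glyoxylate–ene reaction in which the (R)-BINOL–titanium Lewis acid binds the glyoxylate and shields one face, so isobutene adds to give the (R)-α-hydroxy ester (C8) in high ee.

Step 6
Reactants: 10 ethyl (2R)-2-hydroxy-4-methylpent-4-enoate
Product: 11 ethyl (2R)-2-[(tert-butyldimethylsilyl)oxy]-4-methylpent-4-enoate
Conditions: TBSCl, imidazole, DMF, rt
Reagents that add atoms: tert-butyldimethylsilyl chloride (CC(C)(C)[Si](C)(C)Cl)
Why: Standard imidazole-mediated silylation of the secondary alcohol gives an ether that survives every step up to the fluoride cleavage.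

Step 7
Reactants: 11 ethyl (2R)-2-[(tert-butyldimethylsilyl)oxy]-4-methylpent-4-enoate
Product: 13 (2R)-2-[(tert-butyldimethylsilyl)oxy]-4-methylpent-4-enal, via diisobutylaluminium hemiacetal 12 (not isolated)
Conditions: i-Bu2AlH (1.05 equiv), CH2Cl2, −78 °C; aq. potassium sodium tartrate
Reagents that add atoms: none
Why: Partial ester reduction works because the tetrahedral aluminium hemiacetal is stable at −78 °C and releases the aldehyde only on work-up, so C8 is neither over-reduced nor epimerised.

Step 8
Reactants: 13 (2R)-2-[(tert-butyldimethylsilyl)oxy]-4-methylpent-4-enal; 14 methyl propiolate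
Product: 16 methyl (4R)-4-[(tert-butyldimethylsilyl)oxy]-3-hydroxy-6-methyl-2-methylidenehept-6-enoate (C3 epimers), via methyl 2-(diisobutylalumanyl)prop-2-enoate 15 (not isolated)
Conditions: 14, i-Bu2AlH, N-methylmorpholine N-oxide, THF, 0 °C; then 13, 0 °C to rt; aq. potassium sodium tartrate
Reagents that add atoms: none
Why: Vinylalumination (hydroalumination of the propiolate to the α-aluminated acrylate, then 1,2-addition) gives the Morita–Baylis–Hillman-type adduct without amine base, so the α-silyloxy centre is not epimerised and the new carbinol centre is erased in step 9.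

Step 9
Reactants: 16 methyl (4R)-4-[(tert-butyldimethylsilyl)oxy]-3-hydroxy-6-methyl-2-methylidenehept-6-enoate
Product: 17 methyl (2Z,4R)-2-(bromomethyl)-4-[(tert-butyldimethylsilyl)oxy]-6-methylhepta-2,6-dienoate
Conditions: NBS and Me2S premixed, CH2Cl2, 0 °C; then 16, 0 °C to rt
Reagents that add atoms: N-bromosuccinimide (O=C1CCC(=O)N1Br)
Why: Corey–Kim-type activation of the allylic alcohol followed by SN2′ attack of bromide gives the transposed, thermodynamically preferred 2-(bromomethyl)alk-2-enoate with C8 trans to the ester, and premixing leaves no free NBS to attack the isopropenyl group.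

Step 10
Reactants: 18 prop-2-en-1-ol
Product: 19 tert-butyldimethyl(prop-2-en-1-yloxy)silane
Conditions: TBSCl, imidazole, CH2Cl2, rt
Reagents that add atoms: tert-butyldimethylsilyl chloride (CC(C)(C)[Si](C)(C)Cl)
Why: Routine silylation of a primary alcohol.

Step 11
Reactants: 19 tert-butyldimethyl(prop-2-en-1-yloxy)silane; 20 methyl methacrylate
Product: 21 methyl (2E)-4-[(tert-butyldimethylsilyl)oxy]-2-methylbut-2-enoate
Conditions: 20 (5 equiv), second-generation Hoveyda–Grubbs catalyst (3 mol %), CH2Cl2, 40 °C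
Reagents that add atoms: none
Why: Olefin cross-metathesis of a gem-disubstituted acrylate with a terminal allylic ether gives the trisubstituted enoate as the thermodynamically favoured (E)-isomer.

Step 12
Reactants: 21 methyl (2E)-4-[(tert-butyldimethylsilyl)oxy]-2-methylbut-2-enoate
Product: 22 (2E)-4-[(tert-butyldimethylsilyl)oxy]-2-methylbut-2-enoic acid
Conditions: LiOH, THF/MeOH/H2O, 0 °C to rt; then 1 M HCl to pH 4, 0 °C
Reagents that add atoms: lithium hydroxide ([Li+].[OH-])
Why: Saponification of the methyl ester, to which the primary TBS ether and the (E)-olefin are stable.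

Step 13
Reactants: 7 (2R,3R)-3-(but-3-en-1-yl)-3-methyloxirane-2-carbaldehyde; 17 methyl (2Z,4R)-2-(bromomethyl)-4-[(tert-butyldimethylsilyl)oxy]-6-methylhepta-2,6-dienoate
Product: 24 (4R,5S)-4-[(1R)-1-[(tert-butyldimethylsilyl)oxy]-3-methylbut-3-en-1-yl]-5-[(2S,3R)-3-(but-3-en-1-yl)-3-methyloxiran-2-yl]-3-methylideneoxolan-2-one, via open-chain hydroxy ester 23 (not isolated)
Conditions: CrCl2 (10 mol %), carbazole-1,8-bis(4-isopropyloxazoline) ligand (12 mol %), Et3N (25 mol %), Mn powder (2.5 equiv), Cp2ZrCl2 (1.2 equiv), THF, 0 °C to rt, slow addition of 17; aq. NH4Cl; then PPTS (10 mol %), CH2Cl2, rt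
Reagents that add atoms: none
Why: Proposed new method: a chromium-catalysed, ligand-controlled 2-(methoxycarbonyl)allylation used as a double-stereodifferentiating fragment coupling, in which divalent chromium (regenerated by Mn) reduces bromide 17 to an allylchromium species that settles with C8 trans to the ester and adds to aldehyde 7 through a closed six-membered chair (γ-substituent axial, hence syn adduct and cis-lactone), while the ligand on trivalent chromium selects the aldehyde Si face, which is also the Felkin–Anh face (attack anti to the epoxide C–O bond) and lets C6 approach C7 anti to the C8 silyloxy group in the allylic-strain-minimised rotamer, so that C6 (S) and C7 are set together, Cp2ZrCl2 frees the alkoxide from chromium and hydroxy ester 23 lactonises; the closest known reactions are the chromium-catalysed enantioselective 2-(alkoxycarbonyl)allylation of simple aldehydes (Nozaki–Hiyama–Kishi type) and the cis-selective stoichiometric CrCl2 reaction of 2-(bromomethyl)alk-2-enoates, neither shown for a γ-branched chiral bromide paired with an α,β-epoxy aldehyde.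

Step 14
Reactants: 24 (4R,5S)-4-[(1R)-1-[(tert-butyldimethylsilyl)oxy]-3-methylbut-3-en-1-yl]-5-[(2S,3R)-3-(but-3-en-1-yl)-3-methyloxiran-2-yl]-3-methylideneoxolan-2-one
Product: 25 (1(10)Z,4R,5S,6S,7R,8R)-8-[(tert-butyldimethylsilyl)oxy]-4,5-epoxygermacra-1(10),11(13)-dien-12,6-olide (cis-fused lactone)
Conditions: second-generation Grubbs catalyst (10 mol %, in portions), 1,4-benzoquinone (20 mol %), toluene (1 mM), 80 °C
Reagents that add atoms: none
Why: Ring-closing metathesis in which the cis-fused lactone holds both olefin arms on one face, the ruthenium carbene loads at the monosubstituted olefin and closes onto the isopropenyl group, the ten-membered trisubstituted olefin forms as the far less strained (Z)-isomer, and closure onto the α-methylene would need a bridgehead olefin.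

Step 15
Reactants: 25 (1(10)Z,4R,5S,6S,7R,8R)-8-[(tert-butyldimethylsilyl)oxy]-4,5-epoxygermacra-1(10),11(13)-dien-12,6-olide
Product: 26 (1(10)Z,4R,5S,6S,7S,8R)-4,5-epoxy-8-hydroxygermacra-1(10),11(13)-dien-12,6-olide
Conditions: HF·pyridine, pyridine, THF, 0 °C to rt
Reagents that add atoms: none
Why: Pyridine-buffered fluoride cleaves the secondary silyl ether while sparing the trisubstituted epoxide and the α-methylene lactone (the C7 descriptor changes by priority only).

Step 16
Reactants: 26 (1(10)Z,4R,5S,6S,7S,8R)-4,5-epoxy-8-hydroxygermacra-1(10),11(13)-dien-12,6-olide; 22 (2E)-4-[(tert-butyldimethylsilyl)oxy]-2-methylbut-2-enoic acid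
Product: 28 (1(10)Z,4R,5S,6S,7S,8R)-4,5-epoxy-12-oxo-12,6-olidogermacra-1(10),11(13)-dien-8-yl (2E)-4-[(tert-butyldimethylsilyl)oxy]-2-methylbut-2-enoate, via mixed trichlorobenzoic anhydride 27 (not isolated)
Conditions: 22, 2,4,6-trichlorobenzoyl chloride, Et3N, toluene, rt; then 26, DMAP, toluene, rt
Reagents that add atoms: none
Why: Yamaguchi esterification, in which DMAP attacks the mixed anhydride at the less hindered enoyl carbonyl and the acylpyridinium acylates the hindered C8 alcohol with retention at C8 and at the (E)-enoate.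

Step 17
Reactants: 28 (1(10)Z,4R,5S,6S,7S,8R)-4,5-epoxy-12-oxo-12,6-olidogermacra-1(10),11(13)-dien-8-yl (2E)-4-[(tert-butyldimethylsilyl)oxy]-2-methylbut-2-enoate
Product: 29 target, (1(10)Z,4R,5S,6S,7S,8R)-4,5-epoxy-8-[(2E)-4-hydroxy-2-methylbut-2-enoyloxy]germacra-1(10),11(13)-dien-12,6-olide
Conditions: HF·pyridine, pyridine, THF, 0 °C
Reagents that add atoms: none
Why: Buffered fluoride removes the primary allylic silyl ether quickly, and no other group in the molecule reacts under these conditions.

**Compound list**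
1 | but-2-yn-1-ol | CC#CCO | starting material
2 | sodium 2,2-bis(2-methoxyethoxy)-3-methyl-2,5-dihydro-1,2-oxaaluminol-2-uide (cyclic alkenylalanate) | CC1=CCO[Al-]1(OCCOC)OCCOC.[Na+] | intermediate
3 | (2Z)-3-iodobut-2-en-1-ol | C/C(I)=C/CO | intermediate
4 | but-3-enylmagnesium bromide | C=CCC[Mg]Br | starting material
5 | (2Z)-3-methylhepta-2,6-dien-1-ol | C=CCC/C(C)=C\CO | intermediate
6 | [(2S,3R)-3-(but-3-en-1-yl)-3-methyloxiran-2-yl]methanol | C=CCC[C@@]1(C)O[C@H]1CO | intermediate
7 | (2R,3R)-3-(but-3-en-1-yl)-3-methyloxirane-2-carbaldehyde | C=CCC[C@@]1(C)O[C@H]1C=O | intermediate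
8 | ethyl glyoxylate | CCOC(=O)C=O | starting material
9 | 2-methylpropene | CC(C)=C | starting material
10 | ethyl (2R)-2-hydroxy-4-methylpent-4-enoate | CCOC(=O)[C@H](O)CC(C)=C | intermediate
11 | ethyl (2R)-2-[(tert-butyldimethylsilyl)oxy]-4-methylpent-4-enoate | CCOC(=O)[C@H](O[Si](C)(C)C(C)(C)C)CC(C)=C | intermediate
12 | diisobutylaluminium hemiacetal of 11 (hemiacetal carbon as epimers) | CCOC(O[Al](CC(C)C)CC(C)C)[C@H](O[Si](C)(C)C(C)(C)C)CC(C)=C | intermediate
13 | (2R)-2-[(tert-butyldimethylsilyl)oxy]-4-methylpent-4-enal | O=C[C@H](O[Si](C)(C)C(C)(C)C)CC(C)=C | intermediate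
14 | methyl propiolate | C#CC(=O)OC | starting material
15 | methyl 2-(diisobutylalumanyl)prop-2-enoate | C=C(C(=O)OC)[Al](CC(C)C)CC(C)C | intermediate
16 | methyl (4R)-4-[(tert-butyldimethylsilyl)oxy]-3-hydroxy-6-methyl-2-methylidenehept-6-enoate (C3 epimers) | C=C(C(=O)OC)C(O)[C@H](O[Si](C)(C)C(C)(C)C)CC(C)=C | intermediate
17 | methyl (2Z,4R)-2-(bromomethyl)-4-[(tert-butyldimethylsilyl)oxy]-6-methylhepta-2,6-dienoate | COC(=O)/C(CBr)=C/[C@H](O[Si](C)(C)C(C)(C)C)CC(C)=C | intermediate
18 | prop-2-en-1-ol | C=CCO | starting material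
19 | tert-butyldimethyl(prop-2-en-1-yloxy)silane | C=CCO[Si](C)(C)C(C)(C)C | intermediate
20 | methyl methacrylate | C=C(C)C(=O)OC | starting material
21 | methyl (2E)-4-[(tert-butyldimethylsilyl)oxy]-2-methylbut-2-enoate | COC(=O)/C(C)=C/CO[Si](C)(C)C(C)(C)C | intermediate
22 | (2E)-4-[(tert-butyldimethylsilyl)oxy]-2-methylbut-2-enoic acid | OC(=O)/C(C)=C/CO[Si](C)(C)C(C)(C)C | intermediate
23 | methyl (3R,4R)-4-[(tert-butyldimethylsilyl)oxy]-3-[(S)-[(2S,3R)-3-(but-3-en-1-yl)-3-methyloxiran-2-yl](hydroxy)methyl]-6-methyl-2-methylidenehept-6-enoate | COC(=O)C(=C)[C@H]([C@H](O)[C@@H]1O[C@]1(C)CCC=C)[C@H](O[Si](C)(C)C(C)(C)C)CC(C)=C | intermediate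
24 | (4R,5S)-4-[(1R)-1-[(tert-butyldimethylsilyl)oxy]-3-methylbut-3-en-1-yl]-5-[(2S,3R)-3-(but-3-en-1-yl)-3-methyloxiran-2-yl]-3-methylideneoxolan-2-one (H4/H5 cis) | C=C1C(=O)O[C@H]([C@@H]2O[C@]2(C)CCC=C)[C@@H]1[C@H](O[Si](C)(C)C(C)(C)C)CC(C)=C | intermediate
25 | (1(10)Z,4R,5S,6S,7R,8R)-8-[(tert-butyldimethylsilyl)oxy]-4,5-epoxygermacra-1(10),11(13)-dien-12,6-olide | C=C1C(=O)O[C@H]2[C@@H]1[C@H](O[Si](C)(C)C(C)(C)C)C/C(C)=C\CC[C@@]1(C)O[C@@H]21 | intermediate
26 | (1(10)Z,4R,5S,6S,7S,8R)-4,5-epoxy-8-hydroxygermacra-1(10),11(13)-dien-12,6-olide | C=C1C(=O)O[C@H]2[C@@H]1[C@H](O)C/C(C)=C\CC[C@@]1(C)O[C@@H]21 | intermediate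
27 | (2E)-4-[(tert-butyldimethylsilyl)oxy]-2-methylbut-2-enoic 2,4,6-trichlorobenzoic anhydride | O=C(OC(=O)/C(C)=C/CO[Si](C)(C)C(C)(C)C)c1c(Cl)cc(Cl)cc1Cl | intermediate
28 | 8-O-[(2E)-4-[(tert-butyldimethylsilyl)oxy]-2-methylbut-2-enoyl] derivative of 26 (4R,5S,6S,7S,8R; 1(10)Z) | C=C1C(=O)O[C@H]2[C@@H]1[C@H](OC(=O)/C(C)=C/CO[Si](C)(C)C(C)(C)C)C/C(C)=C\CC[C@@]1(C)O[C@@H]21 | intermediate
29 | (1(10)Z,4R,5S,6S,7S,8R)-4,5-epoxy-8-[(2E)-4-hydroxy-2-methylbut-2-enoyloxy]germacra-1(10),11(13)-dien-12,6-olide | C=C1C(=O)O[C@H]2[C@@H]1[C@H](OC(=O)/C(C)=C/CO)C/C(C)=C\CC[C@@]1(C)O[C@@H]21 | target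

**Step count and risks**

Total step count: 17. Longest linear sequence: 10 steps (steps 5–9, then 13–17); the west branch has 4 steps and the side-chain branch 3.

Most likely to fail, first: step 13, the proposed chromium-catalysed coupling. Three control elements (ligand, Felkin–Anh bias of the epoxy aldehyde, bias of the C8 centre) must cooperate, the sense of the C8 bias is argued by analogy only, and the epoxy aldehyde must survive the Lewis-acidic reducing medium. The fallback uses known chemistry and sets out from bromide 17. Pd-catalysed borylation (Pd2(dba)3, B2pin2, DMSO, 50 °C) gives the linear pinacol allylboronate methyl (2E,4R)-4-[(tert-butyldimethylsilyl)oxy]-6-methyl-2-[(4,4,5,5-tetramethyl-1,3,2-dioxaborolan-2-yl)methyl]hepta-2,6-dienoate F1. F1 is heated with aldehyde 7 in toluene at 60–80 °C without any metal. This is the established 2-(alkoxycarbonyl)allylboration: the geometrically fixed boronate (C8 cis to CH2B) reacts through a closed chair to the syn adduct, with Felkin–Anh control by the epoxide. Hydrolytic work-up and PPTS take the borate through hydroxy ester 23 to lactone 24, where the route is rejoined.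

Second: step 14, the ring-closing metathesis. A ten-membered ring with a trisubstituted olefin must close in the presence of a third, catalyst-binding olefin (the α-methylene lactone), so oligomers, olefin migration or closure onto the wrong olefin are possible. The fallback masks the competing olefin and sets out from lactone 24. Me2NH in THF at rt adds to the α-methylene group to give the dimethylamine adduct F2. Its p-toluenesulfonate salt is cyclised with the second-generation Hoveyda–Grubbs catalyst in toluene at 80 °C to the macrocyclic amine F3. MeI converts F3 into the trimethylammonium iodide F4, and aq. NaHCO3 eliminates trimethylamine to regenerate the α-methylene lactone, coming back to the route at 25.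

Third: step 16, acylation of the hindered C8 hydroxyl inside the macrocycle, next to a base-sensitive α-methylene lactone. The fallback moves the acylation before ring closure and sets out from 24. HF·pyridine/pyridine gives the seco alcohol F5, an unhindered open-chain secondary alcohol. Yamaguchi esterification with acid 22 (through anhydride 27) gives the seco ester F6. Ring-closing metathesis of F6 under the conditions of step 14 then delivers 28 directly.

**Further compounds**
F1 | step 13 | methyl (2E,4R)-4-[(tert-butyldimethylsilyl)oxy]-6-methyl-2-[(4,4,5,5-tetramethyl-1,3,2-dioxaborolan-2-yl)methyl]hepta-2,6-dienoate | COC(=O)/C(CB1OC(C)(C)C(C)(C)O1)=C/[C@H](O[Si](C)(C)C(C)(C)C)CC(C)=C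
F2 | step 14 | dimethylamine adduct of 24: 3-[(dimethylamino)methyl] analogue of 24 (C3 epimers, other centres as in 24) | CN(C)CC1C(=O)O[C@H]([C@@H]2O[C@]2(C)CCC=C)[C@@H]1[C@H](O[Si](C)(C)C(C)(C)C)CC(C)=C
F3 | step 14 | 13-(dimethylamino)-11,13-dihydro derivative of 25 (C11 epimers) | CN(C)CC1C(=O)O[C@H]2[C@@H]1[C@H](O[Si](C)(C)C(C)(C)C)C/C(C)=C\CC[C@@]1(C)O[C@@H]21
F4 | step 14 | N-methyl quaternary ammonium iodide of F3 | C[N+](C)(C)CC1C(=O)O[C@H]2[C@@H]1[C@H](O[Si](C)(C)C(C)(C)C)C/C(C)=C\CC[C@@]1(C)O[C@@H]21.[I-]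
F5 | step 16 | (4S,5S)-5-[(2S,3R)-3-(but-3-en-1-yl)-3-methyloxiran-2-yl]-4-[(1R)-1-hydroxy-3-methylbut-3-en-1-yl]-3-methylideneoxolan-2-one | C=C1C(=O)O[C@H]([C@@H]2O[C@]2(C)CCC=C)[C@@H]1[C@H](O)CC(C)=C
F6 | step 16 | (2E)-4-[(tert-butyldimethylsilyl)oxy]-2-methylbut-2-enoate ester of F5 at its secondary hydroxyl | C=C1C(=O)O[C@H]([C@@H]2O[C@]2(C)CCC=C)[C@@H]1[C@H](OC(=O)/C(C)=C/CO[Si](C)(C)C(C)(C)C)CC(C)=C
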